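In a one-step world each substrate meets partner and becomes its product, and both hands see the same partner through time. Call the exposure minus the logarithm of the fraction of right-handed substrate left. The left-handed substrate then has that exposure multiplied by a fixed number. Wednesday's products at 20.0 h read it as 1.89. This ratio of the two logarithms, left hand over right hand, is the selectivity factor, and the excess follows from it: the difference of the fractions left over the sum of the fractions reacted.

common to all: left-handed substrate 0.10 M; right-handed substrate 0.10 M
- Tuesday's: partner 0.20 M; protic impurity 0.010 M; run made earlier
- Sunday's: partner 0.20 M; protic impurity 0.015 M; run made earlier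
- Wednesday's: partner 0.30 M; protic impurity 0.020 M; run made earlier
- flask: partner 0.200 M; protic impurity 0.0200 M; time 2.5 d

- Tuesday's (time / h: left-handed product / %, right-handed product / %, left-handed substrate / %): 3.00: 10.8, 5.2, 38.1; 4.00: 14.2, 9.4, 34.4; 6.00: 20.3, 11.7, 30.7; 10.0: 23.8, 14.2, 24.3; 15.0: 29.6, 18.3, 22.5; 25.0: 35.6, 24.1, 14.9; 40.0: 41.7, 29.7, 10.7
- Sunday's (time / h: left-handed product / %, right-handed product / %, left-handed substrate / %): 2.00: 8.0, 5.4, 39.7; 6.00: 19.2, 10.9, 31.7; 10.0: 24.2, 14.9, 26.1; 15.0: 30.1, 18.5, 20.9; 20.0: 33.2, 22.1, 18.5; 30.0: 35.4, 25.7, 12.4; 40.0: 40.1, 28.8, 10.5
- Wednesday's (time / h: left-handed product / %, right-handed product / %, left-handed substrate / %): 3.00: 17.1, 9.9, 32.9; 5.00: 24.3, 13.0, 28.4; 10.0: 33.7, 20.4, 16.2; 20.0: 41.2, 30.1, 10.0; 40.0: 46.9, 39.3, 1.0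

(scatter of a reading: 1 percentage point)

- partner is single-handed; left-handed substrate and right-handed substrate are mirror images of each other, charged as a racemate, each of them at the stated concentration
- an excess is the difference of the two amounts in percent of their sum
- an excess is below zero if the other one leads
- the handed part of partner does not stay in what it makes, so the products of the two hands are mirror images too

* excess of left-handed product over right-handed product in the product at 3.0 h
* excess of left-handed product over right-handed product in the product at 2.5 d
* part of the left-handed substrate and right-handed substrate charged together that has reacted at 2.5 d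

The flask looks nearly like Sunday's: in both the partner charge matches the two substrates together, but the protic impurity is 0.0200 M in the flask against 0.015 M on Sunday. We suppose each molecule of protic impurity takes one of partner, so usable partner is 90.0% of the charge in the flask and 92.5% on Sunday, and we reckon partner left as that minus the conversion. Sunday's readings end at 40.0 h with 68.9% reacted and exposure 0.858. Its readings from 20.0 h to 40.0 h give a gain of exposure of 0.0452 h⁻¹ per unit of partner fraction.

We start the flask from Sunday's state at 40.0 h, which should err high since the flask has less usable partner, and run it the further 20.0 h. We replace the sagging partner curve by its mean. A first pass, with partner held at its starting value for the stretch, gives 75.6% reacted, so the mean partner is 17.8% of its charge and the exposure 1.02. That gives 74.6% reacted and an excess of 14.4%. A mean wrong by a hundredth of the charge moves the conversion by 0.29 percentage points. For 3.0 h we borrow Sunday's first two readings: a straight line through them gives 6.78% of right-handed product, hence our estimate of an excess of 27.8%.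

The forecast, taking the selectivity as “the same in all three runs”, says 28%, 15% and 74%.

The flask gives 27.8%, 14.5% and 74.1%, from this scheme:

    partner + left-handed substrate → left-handed product (k = 0.621 M⁻¹ h⁻¹)
    partner + right-handed substrate → right-handed product (k = 0.330 M⁻¹ h⁻¹)
    partner → decomposition product (k = 2.10 × 10⁻⁴ h⁻¹)
    partner + protic impurity → quenched reagent (k = 6.05 M⁻¹ h⁻¹)
    partner ⇌ dormant form (K = 0.350, k = 0.111 h⁻¹)

At 2.50 d the flask holds 0% of its protic impurity and 0.0200 M of quenched reagent, 10.0% of the partner charge. The 37% of its own charge of right-handed substrate left in the flask, raised to the power 1.89, gives 15.1% for the left-handed substrate, and the flask holds 15%. The neighbour charged with 0.050 M of partner keeps 89% of its right-handed substrate; the same power gives 80.2%, and that neighbour holds 80% of left-handed substrate.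

(The numbers in the tables come from a simulation for an exercise, and the scatter is random.)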